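**Retrosynthetic overview**
1. Target 15 ⇐ nona-O-benzyl ether 14 by global hydrogenolysis. The C4–C8 interflavan bond is not made by the usual flavan-4-yl cation + epigallocatechin Friedel–Crafts coupling.
2. Upper pyran ring (the only ring built, closed last): O1–C8a by intramolecular SNAr of a benzylic alkoxide on an aryl fluoride, with retention at C2 ⇐ alcohol 12 ⇐ ketone 11 by asymmetric transfer hydrogenation (sets C2).
3. Key step: the C4–C4a bond and the C4 stereocentre by Rh/chiral-diene 1,4-addition of a 2-fluoroarylboronic acid to chalcone 9, whose β-carbon already carries C8 of the lower unit.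
4. Chalcone 9 ⇐ Claisen–Schmidt condensation of 8-formyl-hexa-O-benzyl-epigallocatechin 7 with acetophenone 8; 7 ⇐ C8 bromination, Br/Li exchange and DMF on benzylated (−)-epigallocatechin 1.
5. Ring order: the lower A/C/B rings come intact from 1; the upper A and B rings are bought arenes; the upper C-ring closes in step 8.

**Assumptions:** the target is (2S)-7,3',4'-trihydroxyflavan-(4β→8)-(−)-epigallocatechin (upper unit 2S,4R, 2,4-trans; lower unit 2R,3R). Compounds 1, 8 and 10 are bought. The sense of induction of the Rh/diene catalyst on enone 9 is taken by analogy and is checked on the first run (the C4 epimers are diastereomers); the other ligand antipode is used if needed.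

**Abbreviation:** E8 = (2R,3R)-3,5,7-tris(benzyloxy)-2-[3,4,5-tris(benzyloxy)phenyl]chroman-8-yl (chroman = 3,4-dihydro-2H-chromene).

**Step 1**
Reactants: 1 (−)-epigallocatechin
Product: 2 (2R,3R)-5,7-bis(benzyloxy)-2-[3,4,5-tris(benzyloxy)phenyl]chroman-3-ol
Conditions: BnBr (5.5 equiv), K2CO3 (6 equiv), DMF, −10 °C → rt, Ar
Reagents that add atoms: benzyl bromide, BrCc1ccccc1
Why: Williamson etherification; K2CO3 deprotonates only the five phenols, so the secondary 3-OH stays free and C2/C3 are untouched.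

**Step 2**
Reactants: 2 (2R,3R)-5,7-bis(benzyloxy)-2-[3,4,5-tris(benzyloxy)phenyl]chroman-3-ol
Product: 3 (2R,3R)-3,5,7-tris(benzyloxy)-2-[3,4,5-tris(benzyloxy)phenyl]chroman (E8–H)
Conditions: NaH (1.5 equiv), BnBr (1.5 equiv), cat. Bu4NI, THF/DMF, 0 °C → rt
Reagents that add atoms: benzyl bromide, BrCc1ccccc1
Why: Williamson etherification of the secondary alkoxide; with no free phenol left there is no base-induced C2 epimerisation through a ring-opened quinone methide.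

**Step 3**
Reactants: 3 E8–H
Product: 4 (2R,3R)-3,5,7-tris(benzyloxy)-8-bromo-2-[3,4,5-tris(benzyloxy)phenyl]chroman (E8–Br)
Conditions: NBS (1.0 equiv), CH2Cl2, −78 → 0 °C
Reagents that add atoms: N-bromosuccinimide, O=C1CCC(=O)N1Br
Why: electrophilic aromatic bromination; the phloroglucinol-type A-ring is the most activated ring and reacts at C8 rather than at C6, which is crowded between two benzyloxy groups.

**Step 4**
Reactants: 4 E8–Br
Product: 7 (2R,3R)-3,5,7-tris(benzyloxy)-2-[3,4,5-tris(benzyloxy)phenyl]chroman-8-carbaldehyde (E8–CHO), via aryllithium 5 (not isolated), via lithium aminoalkoxide 6 (not isolated)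
Conditions: n-BuLi (1.1 equiv), THF, −78 °C; DMF (3 equiv), −78 → 0 °C; H2O
Reagents that add atoms: N,N-dimethylformamide, CN(C)C=O
Why: bromine–lithium exchange outruns benzylic deprotonation of the benzyl ethers at −78 °C, and Bouveault formylation stops at the tetrahedral adduct until aqueous work-up.

**Step 5**
Reactants: 7 E8–CHO; 8 1-[3,4-bis(benzyloxy)phenyl]ethan-1-one
Product: 9 (2E)-1-[3,4-bis(benzyloxy)phenyl]-3-(E8)prop-2-en-1-one
Conditions: KOH (aq.), EtOH/THF, rt → 45 °C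
Reagents that add atoms: none
Why: Claisen–Schmidt aldol condensation of a non-enolisable aldehyde; E1cB dehydration gives the conjugated (E)-enone, and no existing stereocentre bears an acidic hydrogen.

**Step 6**
Reactants: 9 (2E)-1-[3,4-bis(benzyloxy)phenyl]-3-(E8)prop-2-en-1-one; 10 [4-(benzyloxy)-2-fluorophenyl]boronic acid (3 equiv)
Product: 11 (3S)-3-[4-(benzyloxy)-2-fluorophenyl]-1-[3,4-bis(benzyloxy)phenyl]-3-(E8)propan-1-one
Conditions: [RhCl(C2H4)2]2 (3 mol%), (S,S)-Ph-bod* (7 mol%), KOH (0.5 equiv), dioxane/H2O 10:1, 60 °C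
Reagents that add atoms: none
Why: Hayashi–Miyaura Rh-catalysed asymmetric conjugate arylation; the chiral diene directs aryl–Rh insertion to the Si face of C-β, which sets the future C4 (S in 11 because the fluoroaryl ring outranks E8; the same centre is 4R in 14), and the Rh enolate is protonated by water.

**Step 7**
Reactants: 11 (3S)-3-[4-(benzyloxy)-2-fluorophenyl]-1-[3,4-bis(benzyloxy)phenyl]-3-(E8)propan-1-one
Product: 12 (1S,3S)-3-[4-(benzyloxy)-2-fluorophenyl]-1-[3,4-bis(benzyloxy)phenyl]-3-(E8)propan-1-ol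
Conditions: RuCl[(S,S)-TsDPEN](p-cymene) (5 mol%), HCO2H/Et3N 5:2, CH2Cl2, 35 °C
Reagents that add atoms: none
Why: Noyori–Ikariya asymmetric transfer hydrogenation of an aryl alkyl ketone; the (S,S)-catalyst gives the (S)-carbinol (as for acetophenone) under catalyst control, which sets the future C2; ArF and benzyl ethers are inert.

**Step 8**
Reactants: 12 (1S,3S)-3-[4-(benzyloxy)-2-fluorophenyl]-1-[3,4-bis(benzyloxy)phenyl]-3-(E8)propan-1-ol
Product: 14 (2S,4R)-7-(benzyloxy)-2-[3,4-bis(benzyloxy)phenyl]-4-(E8)chroman, via sodium alkoxide 13 (not isolated)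
Conditions: NaH (1.5 equiv), DMF, 0 → 90 °C
Reagents that add atoms: none
Why: intramolecular SNAr (six-membered ring) of the alkoxide on the aryl fluoride; the carbinol C–O bond is never broken, so C2 forms with retention (1S → 2S), C4 is untouched, and the 2,4-trans flavan results.

**Step 9**
Reactants: 14 (2S,4R)-7-(benzyloxy)-2-[3,4-bis(benzyloxy)phenyl]-4-(E8)chroman
Product: 15 (2R,3R)-8-[(2S,4R)-2-(3,4-dihydroxyphenyl)-7-hydroxychroman-4-yl]-2-(3,4,5-trihydroxyphenyl)chroman-3,5,7-triol (target)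
Conditions: H2 (1 atm), 20% Pd(OH)2/C, THF/MeOH 1:1, rt; filter under Ar
Reagents that add atoms: none
Why: hydrogenolysis of nine O-benzyl ethers over Pearlman's catalyst under neutral conditions, which leave the interflavan bond, the pyran C–O bonds and all four stereocentres alone.

**Compound list**
1 | (−)-epigallocatechin, (2R,3R)-2-(3,4,5-trihydroxyphenyl)chroman-3,5,7-triol | c1c(O)cc(O)c2c1O[C@H](c1cc(O)c(O)c(O)c1)[C@H](O)C2 | starting material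
2 | (2R,3R)-5,7-bis(benzyloxy)-2-[3,4,5-tris(benzyloxy)phenyl]chroman-3-ol | c1c(OCc3ccccc3)cc(OCc3ccccc3)c2c1O[C@H](c1cc(OCc3ccccc3)c(OCc3ccccc3)c(OCc3ccccc3)c1)[C@H](O)C2 | intermediate
3 | (2R,3R)-3,5,7-tris(benzyloxy)-2-[3,4,5-tris(benzyloxy)phenyl]chroman (E8–H) | c1c(OCc3ccccc3)cc(OCc3ccccc3)c2c1O[C@H](c1cc(OCc3ccccc3)c(OCc3ccccc3)c(OCc3ccccc3)c1)[C@H](OCc1ccccc1)C2 | intermediate
4 | (2R,3R)-3,5,7-tris(benzyloxy)-8-bromo-2-[3,4,5-tris(benzyloxy)phenyl]chroman (E8–Br) | Brc1c(OCc3ccccc3)cc(OCc3ccccc3)c2c1O[C@H](c1cc(OCc3ccccc3)c(OCc3ccccc3)c(OCc3ccccc3)c1)[C@H](OCc1ccccc1)C2 | intermediate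
5 | [(2R,3R)-3,5,7-tris(benzyloxy)-2-[3,4,5-tris(benzyloxy)phenyl]chroman-8-yl]lithium (E8–Li) | [Li]c1c(OCc3ccccc3)cc(OCc3ccccc3)c2c1O[C@H](c1cc(OCc3ccccc3)c(OCc3ccccc3)c(OCc3ccccc3)c1)[C@H](OCc1ccccc1)C2 | intermediate
6 | lithium (dimethylamino)(E8)methanolate (carbinol carbon unassigned) | [Li]OC(N(C)C)c1c(OCc3ccccc3)cc(OCc3ccccc3)c2c1O[C@H](c1cc(OCc3ccccc3)c(OCc3ccccc3)c(OCc3ccccc3)c1)[C@H](OCc1ccccc1)C2 | intermediate
7 | (2R,3R)-3,5,7-tris(benzyloxy)-2-[3,4,5-tris(benzyloxy)phenyl]chroman-8-carbaldehyde (E8–CHO) | O=Cc1c(OCc3ccccc3)cc(OCc3ccccc3)c2c1O[C@H](c1cc(OCc3ccccc3)c(OCc3ccccc3)c(OCc3ccccc3)c1)[C@H](OCc1ccccc1)C2 | intermediate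
8 | 1-[3,4-bis(benzyloxy)phenyl]ethan-1-one | CC(=O)c1ccc(OCc2ccccc2)c(OCc2ccccc2)c1 | starting material
9 | (2E)-1-[3,4-bis(benzyloxy)phenyl]-3-(E8)prop-2-en-1-one | O=C(/C=C/c1c(OCc3ccccc3)cc(OCc3ccccc3)c2c1O[C@H](c1cc(OCc3ccccc3)c(OCc3ccccc3)c(OCc3ccccc3)c1)[C@H](OCc1ccccc1)C2)c1ccc(OCc2ccccc2)c(OCc2ccccc2)c1 | intermediate
10 | [4-(benzyloxy)-2-fluorophenyl]boronic acid | OB(O)c1ccc(OCc2ccccc2)cc1F | starting material
11 | (3S)-3-[4-(benzyloxy)-2-fluorophenyl]-1-[3,4-bis(benzyloxy)phenyl]-3-(E8)propan-1-one | O(Cc1ccccc1)c1ccc(c(F)c1)[C@H](c1c(OCc3ccccc3)cc(OCc3ccccc3)c2c1O[C@H](c1cc(OCc3ccccc3)c(OCc3ccccc3)c(OCc3ccccc3)c1)[C@H](OCc1ccccc1)C2)CC(=O)c1ccc(OCc2ccccc2)c(OCc2ccccc2)c1 | intermediate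
12 | (1S,3S)-3-[4-(benzyloxy)-2-fluorophenyl]-1-[3,4-bis(benzyloxy)phenyl]-3-(E8)propan-1-ol | O(Cc1ccccc1)c1ccc(c(F)c1)[C@H](c1c(OCc3ccccc3)cc(OCc3ccccc3)c2c1O[C@H](c1cc(OCc3ccccc3)c(OCc3ccccc3)c(OCc3ccccc3)c1)[C@H](OCc1ccccc1)C2)C[C@H](O)c1ccc(OCc2ccccc2)c(OCc2ccccc2)c1 | intermediate
13 | sodium (1S,3S)-3-[4-(benzyloxy)-2-fluorophenyl]-1-[3,4-bis(benzyloxy)phenyl]-3-(E8)propan-1-olate | O(Cc1ccccc1)c1ccc(c(F)c1)[C@H](c1c(OCc3ccccc3)cc(OCc3ccccc3)c2c1O[C@H](c1cc(OCc3ccccc3)c(OCc3ccccc3)c(OCc3ccccc3)c1)[C@H](OCc1ccccc1)C2)C[C@H]([O-])c1ccc(OCc2ccccc2)c(OCc2ccccc2)c1.[Na+] | intermediate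
14 | (2S,4R)-7-(benzyloxy)-2-[3,4-bis(benzyloxy)phenyl]-4-(E8)chroman (nona-O-benzyl target) | O(Cc1ccccc1)c1ccc2c(c1)O[C@H](c1ccc(OCc3ccccc3)c(OCc3ccccc3)c1)C[C@H]2c1c(OCc3ccccc3)cc(OCc3ccccc3)c2c1O[C@H](c1cc(OCc3ccccc3)c(OCc3ccccc3)c(OCc3ccccc3)c1)[C@H](OCc1ccccc1)C2 | intermediate
15 | (2R,3R)-8-[(2S,4R)-2-(3,4-dihydroxyphenyl)-7-hydroxychroman-4-yl]-2-(3,4,5-trihydroxyphenyl)chroman-3,5,7-triol | Oc1ccc2c(c1)O[C@H](c1ccc(O)c(O)c1)C[C@H]2c1c(O)cc(O)c2c1O[C@H](c1cc(O)c(O)c(O)c1)[C@H](O)C2 | target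

**Total step count:** 9
**Longest linear sequence:** 9 steps (1 → 15)

**Three steps most likely to fail**

Step 6 (most likely). The β-carbon of 9 carries a 2,6-dialkoxyaryl group, so insertion into the aryl–Rh bond may be slower than protodeboronation of 10, or facial control may erode. The fallback replaces catalytic enantiocontrol by an auxiliary-controlled cuprate addition; it sets out from aldehyde 7 and comes back at ketone 11. Horner–Wadsworth–Emmons olefination of 7 (LiCl, iPr2NEt, MeCN/THF) with diethyl {2-oxo-2-[(4S)-2-oxo-4-phenyl-1,3-oxazolidin-3-yl]ethyl}phosphonate F1 gives (4S)-3-[(2E)-3-(E8)prop-2-enoyl]-4-phenyl-1,3-oxazolidin-2-one F2. [4-(Benzyloxy)-2-fluorophenyl]magnesium bromide F3 (from commercial 4-(benzyloxy)-1-bromo-2-fluorobenzene and Mg, THF) is added with CuBr·SMe2 at −40 °C. In the Mg-chelated s-cis imide the aryl enters anti to the 4-phenyl group, giving (4S)-3-[(3S)-3-[4-(benzyloxy)-2-fluorophenyl]-3-(E8)propanoyl]-4-phenyl-1,3-oxazolidin-2-one F4. AlMe3/MeNHOMe·HCl (CH2Cl2) converts F4 into (3S)-3-[4-(benzyloxy)-2-fluorophenyl]-N-methoxy-N-methyl-3-(E8)propanamide F5 and releases the auxiliary. [3,4-Bis(benzyloxy)phenyl]lithium F6 (from commercial 4-bromo-1,2-bis(benzyloxy)benzene and n-BuLi, −78 °C) adds once to F5 and gives 11.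

Step 8. The aryl fluoride is unactivated, and hot NaH/DMF may give no ring closure or decomposition. The fallback closes the ring by Pd-catalysed C–O coupling of an aryl bromide; it sets out from chalcone 9 and comes back at 14. Commercial 1-(benzyloxy)-3-bromobenzene is iodinated para to the ether oxygen (NIS, cat. TFA, MeCN) to 4-(benzyloxy)-2-bromo-1-iodobenzene F7. Selective iodine–magnesium exchange (iPrMgCl·LiCl, THF, −40 °C) gives [4-(benzyloxy)-2-bromophenyl]magnesium chloride F8, which with B(OMe)3 and then aqueous acid gives [4-(benzyloxy)-2-bromophenyl]boronic acid F9. Under the conditions of step 6, 9 and F9 give (3S)-3-[4-(benzyloxy)-2-bromophenyl]-1-[3,4-bis(benzyloxy)phenyl]-3-(E8)propan-1-one F10. Under the conditions of step 7 this gives (1S,3S)-3-[4-(benzyloxy)-2-bromophenyl]-1-[3,4-bis(benzyloxy)phenyl]-3-(E8)propan-1-ol F11. Intramolecular etherification (Pd(OAc)2, 2-(di-tert-butylphosphino)-1,1'-binaphthyl, Cs2CO3, toluene, 80 °C) then gives 14, again with retention at the carbinol carbon.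

Step 7. The ketone is electron-rich and β,β-diaryl-branched, so transfer hydrogenation may be slow, or the C3 centre may erode catalyst control. The fallback gives up reagent control in favour of separation and recycling; it sets out from 11 and comes back at 12. NaBH4 (THF/MeOH, 0 °C) reduces 11 to 12 together with its carbinol epimer (1R,3S)-3-[4-(benzyloxy)-2-fluorophenyl]-1-[3,4-bis(benzyloxy)phenyl]-3-(E8)propan-1-ol F12. The two are diastereomers and are separated by chromatography; F12 is oxidised back to 11 (Dess–Martin periodinane, CH2Cl2) and recycled.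

**Further compounds**
F1 | step 6 | diethyl {2-oxo-2-[(4S)-2-oxo-4-phenyl-1,3-oxazolidin-3-yl]ethyl}phosphonate | CCOP(=O)(OCC)CC(=O)N1[C@@H](c2ccccc2)COC1=O
F2 | step 6 | (4S)-3-[(2E)-3-(E8)prop-2-enoyl]-4-phenyl-1,3-oxazolidin-2-one | O=C(/C=C/c1c(OCc3ccccc3)cc(OCc3ccccc3)c2c1O[C@H](c1cc(OCc3ccccc3)c(OCc3ccccc3)c(OCc3ccccc3)c1)[C@H](OCc1ccccc1)C2)N1[C@@H](c2ccccc2)COC1=O
F3 | step 6 | [4-(benzyloxy)-2-fluorophenyl]magnesium bromide | Br[Mg]c1ccc(OCc2ccccc2)cc1F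
F4 | step 6 | (4S)-3-[(3S)-3-[4-(benzyloxy)-2-fluorophenyl]-3-(E8)propanoyl]-4-phenyl-1,3-oxazolidin-2-one | O(Cc1ccccc1)c1ccc(c(F)c1)[C@H](c1c(OCc3ccccc3)cc(OCc3ccccc3)c2c1O[C@H](c1cc(OCc3ccccc3)c(OCc3ccccc3)c(OCc3ccccc3)c1)[C@H](OCc1ccccc1)C2)CC(=O)N1[C@@H](c2ccccc2)COC1=O
F5 | step 6 | (3S)-3-[4-(benzyloxy)-2-fluorophenyl]-N-methoxy-N-methyl-3-(E8)propanamide | O(Cc1ccccc1)c1ccc(c(F)c1)[C@H](c1c(OCc3ccccc3)cc(OCc3ccccc3)c2c1O[C@H](c1cc(OCc3ccccc3)c(OCc3ccccc3)c(OCc3ccccc3)c1)[C@H](OCc1ccccc1)C2)CC(=O)N(C)OC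
F6 | step 6 | [3,4-bis(benzyloxy)phenyl]lithium | [Li]c1ccc(OCc2ccccc2)c(OCc2ccccc2)c1
F7 | step 8 | 4-(benzyloxy)-2-bromo-1-iodobenzene | Ic1ccc(OCc2ccccc2)cc1Br
F8 | step 8 | [4-(benzyloxy)-2-bromophenyl]magnesium chloride | Cl[Mg]c1ccc(OCc2ccccc2)cc1Br
F9 | step 8 | [4-(benzyloxy)-2-bromophenyl]boronic acid | OB(O)c1ccc(OCc2ccccc2)cc1Br
F10 | step 8 | (3S)-3-[4-(benzyloxy)-2-bromophenyl]-1-[3,4-bis(benzyloxy)phenyl]-3-(E8)propan-1-one | O(Cc1ccccc1)c1ccc(c(Br)c1)[C@H](c1c(OCc3ccccc3)cc(OCc3ccccc3)c2c1O[C@H](c1cc(OCc3ccccc3)c(OCc3ccccc3)c(OCc3ccccc3)c1)[C@H](OCc1ccccc1)C2)CC(=O)c1ccc(OCc2ccccc2)c(OCc2ccccc2)c1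
F11 | step 8 | (1S,3S)-3-[4-(benzyloxy)-2-bromophenyl]-1-[3,4-bis(benzyloxy)phenyl]-3-(E8)propan-1-ol | O(Cc1ccccc1)c1ccc(c(Br)c1)[C@H](c1c(OCc3ccccc3)cc(OCc3ccccc3)c2c1O[C@H](c1cc(OCc3ccccc3)c(OCc3ccccc3)c(OCc3ccccc3)c1)[C@H](OCc1ccccc1)C2)C[C@H](O)c1ccc(OCc2ccccc2)c(OCc2ccccc2)c1
F12 | step 7 | (1R,3S)-3-[4-(benzyloxy)-2-fluorophenyl]-1-[3,4-bis(benzyloxy)phenyl]-3-(E8)propan-1-ol | O(Cc1ccccc1)c1ccc(c(F)c1)[C@H](c1c(OCc3ccccc3)cc(OCc3ccccc3)c2c1O[C@H](c1cc(OCc3ccccc3)c(OCc3ccccc3)c(OCc3ccccc3)c1)[C@H](OCc1ccccc1)C2)C[C@@H](O)c1ccc(OCc2ccccc2)c(OCc2ccccc2)c1
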